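- north-east: Q 0.20 M; G 7.1 mM (held); the very flask that is asked about, followed so far
- flask: Q 0.20 M; G 7.1 mM (held); time 1.5 h

north-east run (percent of the Q charged)

| time / min | X / % | Q / % |
|---|---|---|
| 3.00 | 10 | 90 |
| 6.00 | 17 | 79 |
| 10.0 | 25 | 69 |
| 12.0 | 26 | 62 |
| 15.0 | 28 | 54 |

(each reading ± 1.5 percentage points)

- the moment within 1.5 h at which there is most X
- the amount of X, in percent of the Q charged, at that time

- at the start none of G is in solution

**The balance.** Adding two columns was the easy step: at 15.0 min the readings of X and Q together came to 82.0 %, so by those readings 18.0 % of the Q charged was neither. I read that as X passing on at a constant kx (per min). I took the fall of Q as pseudo-first-order, with a constant k1 of 0.0426 min⁻¹ from the first and last readings.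

**Mean way.** On that reading the loss was kx times the mean of X times the time. Joining the readings by chords gave a mean X of 18.1 %, so kx came to 0.0663 min⁻¹.

**Slope way.** Over the last stretch, X made minus the measured rise, divided by the mean X there, gave 0.0762 min⁻¹. That rise, 3 percentage points, is smaller than the loss behind the mean way, with the same scatter on each reading, so I took the slope as the one that cheats and kept the mean.

**Peak ratio.** X stops rising when k1 times Q equals kx times X, so at the top X/Q equals the peak ratio r = k1/kx, here 0.642. For consecutive first-order steps from a start without X, the height as a share of the Q charged is r raised to the power one over one minus r, which gave me 29.0 % at 0.311 h.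

**The forecast.** It gave 0.32 h (0.24 h to 0.43 h) and 29 % (27 % to 32 %), reasoning that “X is passing on to something unseen”. Its time lay slightly later than mine.

**The result.** The flask reached its most X at 0.357 h, with 29.6 %.

    G ⇌ L, rate k1*(csat - [L]) (kL = 0.0815 s⁻¹)
    Q + L → X (k = 0.116 M⁻¹ s⁻¹)
    L ⇌ Z (K = 21.2, k = 3.71 × 10⁻⁴ s⁻¹)
    X ⇌ E (K = 14.6, k = 0.00110 s⁻¹)

In this flask at 0.357 h Q stood at 41.5 %, and r times that is 26.7 %, beside X at 29.6 %. A neighbour flask charged with 0.80 M of Q kept 3.6 % of its Q at 1.50 h, a mean constant of 0.0370 min⁻¹. Over kx that makes r 0.557, and the height rule gives 26.7 %. That neighbour's best was 23.9 %.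

The earlier runs and the new flask were computed from invented constants.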